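# Synthesis proposal for 3-(3-hydroxy-2-methoxyphenyl)-5,6,7-trimethoxy-4H-chromen-4-one (14)

## Analysis of the target

Compound 14 is an isoflavone. A benzo ring A is fused to a 4-pyranone ring C (O1, C2, C3, C4, C4a, C8a), and aryl ring B sits on C3. Ring A carries methoxy groups on C5, C6 and C7 and hydrogen on C8, while ring B carries a methoxy group on C2' and the only free hydroxyl on C3'. There is no stereocentre, and the C3–C1' axis (one methoxy group and one hydrogen facing C2–H and the C4 carbonyl) rotates freely, so the compound is achiral. Three places are sensitive: C2, a vinylogous formate carbon that hydroxide, alkoxide and amines attack with opening of ring C; the C5 methoxy group, peri to the carbonyl and the first to fall to Lewis acids; and the electron-rich B-ring phenol. The difficulty lies in the oxygen pattern rather than the skeleton, because ring A is pentasubstituted with four oxygens and five oxygen substituents must end as four methyl ethers and one phenol. The strategy rests on ring A: the oxygens on C6 and C8a are para to each other and those on C5 and C7 flank C6, which is the pattern of 2,6-dimethoxy-1,4-benzoquinone 10 in reduced form. The two unsubstituted carbons of 10 are equivalent and become C4a and C8, so bonding C4 to either one gives the same compound. The remainder, C2–C3–C4 with ring B, is an arylmalondialdehyde in which C4 is the free aldehyde and C2 a masked one.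

## Retrosynthetic reasoning

**14 ⇒ 13 (O3'–acyl bond).**
- The free phenol is carried as the pivalate 13.
- An ester is preferred to an ether for three reasons. It offers an excited quinone only strong primary C–H bonds. It withdraws electron density from ring B. It leaves by alkoxide exchange, which touches none of the four methyl ethers.
- The forward reaction must remove a hindered aryl ester without destroying the base-sensitive C2 position.

**13 ⇒ 12 (C6 O–CH3 bond).**
- Removing a methyl group that the target needs is what makes the quinone usable, because the oxygen on C6 begins as a quinone carbonyl and appears as a hydroxyl.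
- Compound 12 has exactly one free hydroxyl, so the forward methylation raises no selectivity question.

**12 ⇒ 11 ⇒ 9 + 10 (O1–C2 and C4–C4a).**
- These are the two bonds that tie ring A to the three-carbon unit.
- Cutting them releases ring A as the symmetric, purchasable quinone 10 with all four oxygens in place. The rest of the molecule is released as the single enal 9.
- A cut at C3–C1', C3–C4 or O1–C8a would leave a pentasubstituted ring A still to be built.
- The forward step is redox-neutral: the quinone supplies the oxidising power to take the formyl hydrogen and accepts it back as hydroquinone 11.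
- The step must achieve formyl hydrogen abstraction, C-acylation rather than O-acylation, and closure by the one hydroxyl that lies ortho to the new ketone, with expulsion of the methoxy group on C2.

**9 ⇒ 8 (enol O–CH3 bond).**
- In the arylmalondialdehyde 8 the two formyl carbons are equivalent, so O-methylation can give only one constitution.
- The alkene geometry is lost again when ring C closes.
- A methoxy leaving group is chosen because it is photochemically quiet.

**8 ⇒ 7 ⇒ 6 ⇒ 5 (bond between the aryl-bearing carbon and one formyl carbon).**
- The aryl-bearing carbon of enol ether 5 is its nucleophilic carbon, and a Vilsmeier reagent adds the missing carbon there.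
- This formylation does not stop at 9. The trimethinium salt 6 exchanges its oxygen terminus on aqueous work-up and settles as the vinylogous formamide 7.
- Compound 7 cannot serve in the photoreaction for three reasons. Its amino group would quench the quinone triplet by electron transfer. Its N-methyl hydrogens are easily abstracted. The amine released on ring closure would displace the methoxy groups of 10.
- The nitrogen is therefore removed by acid hydrolysis to 8 before the methyl group is put on.

**5 ⇒ 3 + 4 (the C=C bond).**
- A methoxymethylene Wittig reaction adds one carbon to aldehyde 3 and delivers it at the enol ether oxidation level that the formylation needs.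
- No separate arylacetaldehyde has to be handled.

**3 ⇒ 2 ⇒ 1 (O3–acyl, then O2–CH3).**
- The two hydroxyls of 1 differ in acidity because only O2 is conjugated with the formyl group.
- Methylation of the monoanion should address O2, and the remaining hydroxyl of 2 then takes the pivaloyl group.

## Alternatives that were turned down

**Alternative 1:**
- **Disconnection.** C3–C4 and O1–C2 are cut at the isoflavanone level. Ring A arrives as 6-hydroxy-2,3,4-trimethoxybenzaldehyde A2. Ring B arrives with C2 and C3 as 1-(benzyloxy)-3-ethynyl-2-methoxybenzene A3.
- **Forward key step.** A gold(I) or rhodium(I) catalyst has to deliver the formyl C–H across the triple bond with the acyl carbon on the internal, aryl-bearing carbon. The phenol then closes the ring by oxa-Michael addition to the terminal methylene, giving racemic isoflavanone A1.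
- **For it.** Both halves are short, and all three A-ring methyl ethers are present from the start, so no late methylation is needed. A thermal catalytic step scales more easily than a photoreaction. The whole sequence needs about seven operations against nine here. On step count and on scalability it is the stronger plan.
- **Against it.**
  - The step depends on branched regiochemistry. Delivery of the acyl group to the terminal carbon would give a chalcone-type enone and hence the flavanone skeleton.
  - The formyl group of A2 sits between a hydroxyl and a methoxy group and is fed by three donors. This slows C–H activation and leaves room for decarbonylation.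
  - A1 is one oxidation level too low. A stereocentre at C3 is made only to be destroyed by dehydrogenation of C2–C3 in the presence of two electron-rich rings.
  - The benzyl ether must then be removed without reducing the new C2=C3 bond.
- **Comparison.** The chosen strategy gives the chromone oxidation level directly. It removes the regiochemical question by symmetry and uses no metal.

**Alternative 2:**
- **Disconnection.** Only C3–C4 is cut, at the 3-hydroxyisoflavanone level. The substrate is the keto-aldehyde 6-{2-[3-(benzyloxy)-2-methoxyphenyl]-2-oxoethoxy}-2,3,4-trimethoxybenzaldehyde A5. It is made by O-alkylating A2 with 1-[3-(benzyloxy)-2-methoxyphenyl]-2-bromoethanone A6.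
- **Forward key step.** A triazolium-derived carbene converts the formyl carbon into an acyl anion equivalent. This adds to the tethered ketone in a 6-exo-trig closure and gives the racemic tertiary alcohol A4.
- **For it.** Intramolecular aldehyde–ketone benzoin closure to 3-hydroxychromanones is a well-behaved organocatalytic reaction type. Chemoselectivity is built in, since only the aldehyde can be umpoled, and the conditions are mild. Its key step is less risky than the photoacylation.
- **Against it.**
  - The aldehyde is di-ortho-substituted and electron-rich, and the ketone is flanked by a methoxy group. The benzoin addition is reversible, so the congested adduct may not be favoured.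
  - Dehydration of A4 is awkward. Ionisation at C3 is opposed by the adjacent carbonyl, the C2 hydrogens are not acidic, and α-ketol or aryl shifts can compete.
  - A stereocentre is again made and erased.
  - A6 needs about five steps from 1, so the line runs to roughly nine steps plus the preparation of A2.
- **Comparison.** The chosen strategy forms two skeletal bonds in its key step instead of one. It needs no later dehydration and is no longer.

**Alternative 3:**
- **Disconnection.** O1–C8a is cut. The substrate is the chelated enol (Z)-3-hydroxy-2-[2-methoxy-3-(pivaloyloxy)phenyl]-1-(2,3,4-trimethoxyphenyl)prop-2-en-1-one A8.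
- **Forward key step.** Anodic oxidation in a fluorinated alcohol takes an electron from the trimethoxyaryl ring and the enol oxygen attacks the free ortho carbon. Loss of a second electron and two protons gives A7, which is identical with 13.
- **For it.** Ring A comes from a cheap trimethoxyarene with every methyl ether in place, and current is the only oxidant. The attacked carbon is para to the central methoxy group, where a radical cation carries positive charge. The product is one step from the target. In avoiding the late methylation it is stronger.
- **Against it.**
  - The ring to be oxidised carries the acyl group, which raises its potential. A8 also offers two rival donors, the dicarbonyl enol and ring B. Oxidation at the enol would give a C3 radical that dimerises or is trapped by solvent.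
  - A7 has a fourth oxygen on ring A and is easier to oxidise than A8, so over-oxidation is built in.
  - Ipso attack at the methoxy-bearing ortho carbon would give a 7,8-dimethoxy isomer.
  - Closure of an enol oxygen onto an acyl-deactivated arene has no close precedent.
  - The arylacetic acid, acylation, formylation, electrolysis and deprotection add up to about nine steps, so nothing is saved.
- **Comparison.** The chosen strategy brings the C8a oxygen in with the quinone. It therefore needs no C–H oxidation at all.

Key step: step 7

Assumption: the target has no stereocentre and no configurationally stable axis, so it is one achiral compound and no enantiocontrol is called for.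

## Route

Step 1
Reactants: 1 2,3-dihydroxybenzaldehyde
Product: 2 3-hydroxy-2-methoxybenzaldehyde
Conditions: K2CO3 (1.0 equiv), MeI (1.05 equiv), DMF, rt
Reagents that add atoms: methyl iodide, CI
Why: Williamson methylation of the monoanion; the 2-OH is the more acidic one because its phenoxide is conjugated with the ortho formyl group, so one equivalent of weak base places the charge on O2 and alkylation follows there, while dianion conditions, which would reverse the site, are avoided. Doubly methylated material is neutral and is removed by base extraction of phenol 2.

Step 2
Reactants: 2 3-hydroxy-2-methoxybenzaldehyde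
Product: 3 3-formyl-2-methoxyphenyl pivalate
Conditions: PivCl (1.1 equiv), Et3N (1.5 equiv), DMAP (5 mol %), CH2Cl2, 0 °C to rt
Reagents that add atoms: pivaloyl chloride, CC(C)(C)C(=O)Cl
Why: DMAP-catalysed O-acylation of the only hydroxyl present; the aldehyde and the methyl ether are inert.

Step 3
Reactants: 3 3-formyl-2-methoxyphenyl pivalate; 4 (methoxymethyl)triphenylphosphonium chloride
Product: 5 (E/Z)-2-methoxy-3-(2-methoxyvinyl)phenyl pivalate
Conditions: 4 (1.3 equiv), NaHMDS (1.2 equiv), THF, 0 °C; then 3, −78 °C to 0 °C
Reagents that add atoms: (methoxymethyl)triphenylphosphonium chloride 4, COC[P+](c1ccccc1)(c1ccccc1)c1ccccc1.[Cl-]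
Why: Wittig methoxymethylenation; the ylide is preformed with a deficit of a non-nucleophilic base so that no free base meets the aryl ester, and at low temperature the aldehyde outruns the neopentyl-type ester carbonyl. The E/Z mixture is used as such because both isomers react at the same carbon in step 4.

Step 4
Reactants: 5 (E/Z)-2-methoxy-3-(2-methoxyvinyl)phenyl pivalate
Product: 7 (E)-3-(dimethylamino)-2-[2-methoxy-3-(pivaloyloxy)phenyl]acrylaldehyde, via methoxytrimethinium chloride 6 (not isolated)
Conditions: (COCl)2 (1.3 equiv), DMF (1.5 equiv), CH2Cl2, 0 °C; then 5, 0 °C to 40 °C; then ice-cold aq K2CO3 (pH 9), short contact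
Reagents that add atoms: N,N-dimethylformamide, CN(C)C=O; water, O
Why: Vilsmeier–Haack formylation of an enol ether; the chloroiminium ion attacks the carbon β to oxygen, which bears the aryl group, and proton loss gives salt 6. In weakly alkaline water the oxygen terminus of 6, the poorer donor, is exchanged and the vinylogous formamide 7 is the thermodynamic sink, which is the behaviour that turns vinyl ethers into aminoacroleins. Brief contact with cold carbonate leaves the pivalate alone.

Step 5
Reactants: 7 (E)-3-(dimethylamino)-2-[2-methoxy-3-(pivaloyloxy)phenyl]acrylaldehyde
Product: 8 2-[2-methoxy-3-(pivaloyloxy)phenyl]malondialdehyde (enol form)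
Conditions: 2 M aq HCl–THF (1:2), 45 °C
Reagents that add atoms: water, O
Why: Acid hydrolysis of a vinylogous amide (enamine hydrolysis); protonation gives an iminium ion, water adds, and the amine leaves as its salt and cannot re-add. Aryl pivalate and aryl methyl ethers are inert to dilute acid, and 8, an acid of roughly carboxylic strength, can be purified through a bicarbonate extract.

Step 6
Reactants: 8 2-[2-methoxy-3-(pivaloyloxy)phenyl]malondialdehyde (enol form)
Product: 9 (E)-3-methoxy-2-[2-methoxy-3-(pivaloyloxy)phenyl]acrylaldehyde
Conditions: TMSCHN2 (1.2 equiv), toluene–MeOH (4:1), 0 °C
Reagents that add atoms: (trimethylsilyl)diazomethane, C[Si](C)(C)C=[N+]=[N-]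
Why: Diazoalkane O-methylation of an acidic enol, as in the esterification of a carboxylic acid; proton transfer is followed by attack of the enolate oxygen on the methyldiazonium ion under neutral conditions. The two formyl groups of 8 are equivalent, so one constitution results; the push–pull alkene should settle as the E isomer, and any Z isomer is equally usable.

Step 7
Reactants: 9 (E)-3-methoxy-2-[2-methoxy-3-(pivaloyloxy)phenyl]acrylaldehyde; 10 2,6-dimethoxy-1,4-benzoquinone
Product: 12 6-hydroxy-5,7-dimethoxy-3-[2-methoxy-3-(pivaloyloxy)phenyl]-4H-chromen-4-one, via acylhydroquinone 11 (not isolated)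
Conditions: 9 (1.0 equiv), 10 (1.5 equiv), hν (405 nm LED), degassed MeCN–CH2Cl2 (1:1, 0.03 M), Ar, 20 °C; then TsOH·H2O (10 mol %), 40 °C
Reagents that add atoms: none
Why: Light of 405 nm is absorbed only by 10, whose triplet abstracts the formyl hydrogen of 9, the weakest and most hydridic C–H bond on offer, leaving a semiquinone and an alkenoyl σ-radical that does not lose CO because a vinyl radical would result. The acyl radical forms the C4–C4a bond at a free ring carbon, either inside the radical pair or by addition to ground-state 10 followed by hydrogen return from the semiquinone, and enolisation gives 11 with no net change of oxidation level. The closest known reaction type is the photo-Friedel–Crafts acylation of 1,4-quinones with aldehydes, which accepts enals and whose products have been closed to chromanones; only the donor-substituted quinone and the β-alkoxy group of the enal are new here. Site selectivity needs no control because C3 and C5 of 10 are exchanged by its twofold axis, and addition there leaves a radical on C2 that is stabilised by both its methoxy group and the C1 carbonyl. The step needs C-acylation rather than O-acylation, and the excess of 10 favours capture of escaped acyl radicals by the C=C bond of ground-state quinone, a path that can only give the C-acyl product. With a trace of acid the hydroxyl ortho to the ketone adds to the β-carbon (6-endo-trig) and methanol leaves, the addition–elimination that also closes 2-hydroxyaryl enaminones to chromones; the other hydroxyl is meta to the ketone, cannot reach C2, and remains as the C6–OH of 12. E/Z scrambling of 9 or 11 by energy transfer is harmless because C2 passes through an sp3 stage, and no stereocentre is formed. The pivalate offers only strong primary C–H bonds and lowers the donor strength of ring B, which limits hydrogen abstraction and electron-transfer quenching at the wrong places.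

Step 8
Reactants: 12 6-hydroxy-5,7-dimethoxy-3-[2-methoxy-3-(pivaloyloxy)phenyl]-4H-chromen-4-one
Product: 13 5,6,7-trimethoxy-3-[2-methoxy-3-(pivaloyloxy)phenyl]-4H-chromen-4-one
Conditions: MeI (3 equiv), K2CO3 (2 equiv), dry acetone, reflux
Reagents that add atoms: methyl iodide, CI
Why: Williamson methylation of the only free phenol; it lies between two methoxy groups, hence the excess of a small electrophile and heat. Anhydrous carbonate leaves the pivalate and ring C intact.

Step 9
Reactants: 13 5,6,7-trimethoxy-3-[2-methoxy-3-(pivaloyloxy)phenyl]-4H-chromen-4-one
Product: 14 3-(3-hydroxy-2-methoxyphenyl)-5,6,7-trimethoxy-4H-chromen-4-one (target)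
Conditions: K2CO3 (2 equiv), dry MeOH–CH2Cl2 (4:1), 0 °C to rt; then 1 M HCl to pH 4–5
Reagents that add atoms: none
Why: Base-mediated transesterification (methanolysis) of an aryl ester; the phenoxide leaving group lets even a pivalate exchange near room temperature. Methoxide may add reversibly at C2 and open ring C to a β-methoxyenone phenoxide, but without water C2 is not lost, and the acid quench recloses the ring by the same addition–elimination as in step 7.

## Compound list

1 | 2,3-dihydroxybenzaldehyde | O=Cc1cccc(O)c1O | starting material
2 | 3-hydroxy-2-methoxybenzaldehyde | COc1c(O)cccc1C=O | intermediate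
3 | 3-formyl-2-methoxyphenyl pivalate | COc1c(C=O)cccc1OC(=O)C(C)(C)C | intermediate
4 | (methoxymethyl)triphenylphosphonium chloride | COC[P+](c1ccccc1)(c1ccccc1)c1ccccc1.[Cl-] | starting material
5 | (E/Z)-2-methoxy-3-(2-methoxyvinyl)phenyl pivalate (mixture of alkene isomers) | COC=Cc1cccc(OC(=O)C(C)(C)C)c1OC | intermediate
6 | N-{3-methoxy-2-[2-methoxy-3-(pivaloyloxy)phenyl]allylidene}-N-methylmethanaminium chloride (not isolated, geometry not fixed) | COC=C(C=[N+](C)C)c1cccc(OC(=O)C(C)(C)C)c1OC.[Cl-] | intermediate
7 | (E)-3-(dimethylamino)-2-[2-methoxy-3-(pivaloyloxy)phenyl]acrylaldehyde | CN(C)/C=C(/C=O)c1cccc(OC(=O)C(C)(C)C)c1OC | intermediate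
8 | 2-[2-methoxy-3-(pivaloyloxy)phenyl]malondialdehyde, drawn as its enol | OC=C(C=O)c1cccc(OC(=O)C(C)(C)C)c1OC | intermediate
9 | (E)-3-methoxy-2-[2-methoxy-3-(pivaloyloxy)phenyl]acrylaldehyde | CO/C=C(/C=O)c1cccc(OC(=O)C(C)(C)C)c1OC | intermediate
10 | 2,6-dimethoxy-1,4-benzoquinone | COC1=CC(=O)C=C(OC)C1=O | starting material
11 | (E/Z)-1-(3,6-dihydroxy-2,4-dimethoxyphenyl)-3-methoxy-2-[2-methoxy-3-(pivaloyloxy)phenyl]prop-2-en-1-one (not isolated) | COC=C(C(=O)c1c(O)cc(OC)c(O)c1OC)c1cccc(OC(=O)C(C)(C)C)c1OC | intermediate
12 | 6-hydroxy-5,7-dimethoxy-3-[2-methoxy-3-(pivaloyloxy)phenyl]-4H-chromen-4-one | COc1cc2occ(-c3cccc(OC(=O)C(C)(C)C)c3OC)c(=O)c2c(OC)c1O | intermediate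
13 | 5,6,7-trimethoxy-3-[2-methoxy-3-(pivaloyloxy)phenyl]-4H-chromen-4-one | COc1cc2occ(-c3cccc(OC(=O)C(C)(C)C)c3OC)c(=O)c2c(OC)c1OC | intermediate
14 | 3-(3-hydroxy-2-methoxyphenyl)-5,6,7-trimethoxy-4H-chromen-4-one (achiral) | COc1cc2occ(-c3cccc(O)c3OC)c(=O)c2c(OC)c1OC | target

## Step count and least certain steps

Total steps: 9. Longest linear sequence: 9 (1 to 14). Compounds 4 and 10 are bought.

**Step 7 (key step).** Several processes can go wrong.
- Hydrogen abstraction may be inefficient, because two methoxy donors give the lowest quinone triplet more charge-transfer character.
- The nucleophilic acyl radical may add slowly, because the free ring carbon is also the β-carbon of an enol ether.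
- O-acylation of the semiquinone may compete.
- The quinone carbonyl may undergo Paternò–Büchi addition to the push–pull alkene.
- The hydroquinone product may quench the triplet as it accumulates.

The fallback keeps the symmetry argument but replaces the radical bond formation by ionic chemistry. It sets out from 5 and 10 and returns at 12. Mild acid hydrolysis of enol ether 5 gives [2-methoxy-3-(pivaloyloxy)phenyl]acetaldehyde F1, and Pinnick oxidation gives [2-methoxy-3-(pivaloyloxy)phenyl]acetic acid F2. Dithionite reduction of 10 gives 2,6-dimethoxybenzene-1,4-diol F3. Friedel–Crafts acylation of F3 by F2 in BF3·OEt2 can occur only at the two equivalent free carbons. It gives the deoxybenzoin 1-(3,6-dihydroxy-2,4-dimethoxyphenyl)-2-[2-methoxy-3-(pivaloyloxy)phenyl]ethanone F4. One-carbon closure with DMF, BF3·OEt2 and MsCl, which tolerates free phenols, then gives 12.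

**Step 4 (with its sequel, step 5).** The weak chloroiminium electrophile may attack the hindered, aryl-conjugated enol-ether carbon only sluggishly. The hydrogen chloride released may meanwhile oligomerise the enol ether. The later hydrolysis of the vinylogous amide may also be slow enough to erode the dialdehyde by deformylation. The fallback sets out from 5 and returns at 9, bypassing 6 to 8 and all nitrogen. BF3·OEt2-catalysed addition of trimethyl orthoformate across the enol ether (Müller-Cunradi–Pieroh type) gives 3-(1,1,3,3-tetramethoxypropan-2-yl)-2-methoxyphenyl pivalate F5. Partial hydrolysis with one equivalent of water and catalytic TsOH unmasks one acetal, and β-elimination then delivers 9.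

**Step 9.** Exchange at the hindered ester is slow, which prolongs exposure of C2 to methoxide. Adventitious water would then turn reversible ring opening into irreversible loss of C2. The fallback sets out from 13, returns at 14, and makes the failure mode the plan. Aqueous KOH in ethanol cleaves the ester and degrades ring C completely to 1-(6-hydroxy-2,3,4-trimethoxyphenyl)-2-(3-hydroxy-2-methoxyphenyl)ethanone F6. The DMF, BF3·OEt2 and MsCl closure then rebuilds C2 and gives 14 directly.

**Step 1.** Proton exchange between the two oxygens may let the more nucleophilic O3 phenoxide compete, and a second methylation may follow. The fallback sets out from 1 and returns at 3 with the order of events reversed. One equivalent of PivCl with Et3N acylates the unchelated 3-OH, and any 2-O-acyl isomer relaxes by acyl shift to the chelated one, giving 3-formyl-2-hydroxyphenyl pivalate F7. Mitsunobu methylation (MeOH, PPh3, DIAD) then caps the 2-OH without generating a phenoxide that could trigger acyl migration, giving 3.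

**Step 3.** The aryl pivalate may transfer its acyl group to the ylide or to traces of free base. The fallback sets out from 2 and returns at 5. The Wittig reaction is run on the free phenol with a second equivalent of ylide to carry it as its phenoxide, giving (E/Z)-2-methoxy-3-(2-methoxyvinyl)phenol F8. This is pivaloylated under the basic conditions of step 2, which the enol ether tolerates.

## Further compounds

F1 | step 7 | [2-methoxy-3-(pivaloyloxy)phenyl]acetaldehyde | COc1c(CC=O)cccc1OC(=O)C(C)(C)C
F2 | step 7 | [2-methoxy-3-(pivaloyloxy)phenyl]acetic acid | COc1c(CC(=O)O)cccc1OC(=O)C(C)(C)C
F3 | step 7 | 2,6-dimethoxybenzene-1,4-diol | COc1cc(O)cc(OC)c1O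
F4 | step 7 | 1-(3,6-dihydroxy-2,4-dimethoxyphenyl)-2-[2-methoxy-3-(pivaloyloxy)phenyl]ethanone | COc1cc(O)c(C(=O)Cc2cccc(OC(=O)C(C)(C)C)c2OC)c(OC)c1O
F5 | step 4 | 3-(1,1,3,3-tetramethoxypropan-2-yl)-2-methoxyphenyl pivalate | COC(OC)C(C(OC)OC)c1cccc(OC(=O)C(C)(C)C)c1OC
F6 | step 9 | 1-(6-hydroxy-2,3,4-trimethoxyphenyl)-2-(3-hydroxy-2-methoxyphenyl)ethanone | COc1cc(O)c(C(=O)Cc2cccc(O)c2OC)c(OC)c1OC
F7 | step 1 | 3-formyl-2-hydroxyphenyl pivalate | O=Cc1cccc(OC(=O)C(C)(C)C)c1O
F8 | step 3 | (E/Z)-2-methoxy-3-(2-methoxyvinyl)phenol | COC=Cc1cccc(O)c1OC
A1 | alternative 1 | 3-[3-(benzyloxy)-2-methoxyphenyl]-5,6,7-trimethoxychroman-4-one, racemate, one enantiomer drawn arbitrarily | COc1cc2OC[C@H](c3cccc(OCc4ccccc4)c3OC)C(=O)c2c(OC)c1OC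
A2 | alternative 1 | 6-hydroxy-2,3,4-trimethoxybenzaldehyde | COc1cc(O)c(C=O)c(OC)c1OC
A3 | alternative 1 | 1-(benzyloxy)-3-ethynyl-2-methoxybenzene | C#Cc1cccc(OCc2ccccc2)c1OC
A4 | alternative 2 | 3-[3-(benzyloxy)-2-methoxyphenyl]-3-hydroxy-5,6,7-trimethoxychroman-4-one, racemate, one enantiomer drawn arbitrarily | COc1cc2OC[C@@](O)(c3cccc(OCc4ccccc4)c3OC)C(=O)c2c(OC)c1OC
A5 | alternative 2 | 6-{2-[3-(benzyloxy)-2-methoxyphenyl]-2-oxoethoxy}-2,3,4-trimethoxybenzaldehyde | COc1cc(OCC(=O)c2cccc(OCc3ccccc3)c2OC)c(C=O)c(OC)c1OC
A6 | alternative 2 | 1-[3-(benzyloxy)-2-methoxyphenyl]-2-bromoethanone | COc1c(OCc2ccccc2)cccc1C(=O)CBr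
A7 | alternative 3 | 5,6,7-trimethoxy-3-[2-methoxy-3-(pivaloyloxy)phenyl]-4H-chromen-4-one (identical with 13) | COc1cc2occ(-c3cccc(OC(=O)C(C)(C)C)c3OC)c(=O)c2c(OC)c1OC
A8 | alternative 3 | (Z)-3-hydroxy-2-[2-methoxy-3-(pivaloyloxy)phenyl]-1-(2,3,4-trimethoxyphenyl)prop-2-en-1-one | COc1ccc(C(=O)/C(=C\O)c2cccc(OC(=O)C(C)(C)C)c2OC)c(OC)c1OC
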